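The carbocyclic ring of the coumarin (C4a, C5–C8, C8a) is built onto a ready-made 3,4-dimethyl-2-pyranone. A photochemical Wolff rearrangement and ketene–alkyne benzannulation forges four ring bonds in one operation. It places a free phenol, the alkyne substituent and a silyl ether on adjacent carbons, which is the C5–O, C6–prenyl, C7–O pattern of the target, with the two oxygens already told apart. Its precursors are 6-(diazoacetyl)-3,4-dimethyl-2-pyranone and a prenyl-substituted triisopropylsiloxyalkyne. The C8 acyl group is then attached by formylation and chromium-mediated coupling with a cyclohexenyl triflate, whose cis-5,6 and carbinol centres come from a chelate-controlled Claisen rearrangement.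

Key step: step 4

Remark: primed locants refer to the cyclohexene ring (C1′ carries the ketone carbonyl). In the target the C5′ methyl and C6′ 1-hydroxyethyl groups are cis, so the side chain is planned for the (5′R,6′R,1″S) arrangement and not for the trans product of an enolate aldol on a 3-methylcyclohexanone.

**Step 1**
Reactants: 1 diethyl oxalate; 2 ethyl 2,3-dimethylbut-2-enoate
Product: 4 3,4-dimethyl-2-oxo-2H-pyran-6-carboxylic acid, via potassium dienolate 3 (not isolated)
Conditions: KOEt, EtOH/Et2O, 0 °C→rt; then conc. HCl, 100 °C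
Reagents that add atoms: water, O
Why: Vinylogous Claisen condensation at a γ-methyl group of 2 with diethyl oxalate is driven by the stabilised dienolate, and hot acid then lactonises the enol onto the enoate ester and hydrolyses the remaining ester, the classical entry to 2-pyranone-6-carboxylic acids.

**Step 2**
Reactants: 4 3,4-dimethyl-2-oxo-2H-pyran-6-carboxylic acid
Product: 6 6-(2-diazoacetyl)-3,4-dimethyl-2H-pyran-2-one, via acid chloride 5 (not isolated)
Conditions: (COCl)2, cat. DMF, CH2Cl2, 0 °C→rt; evaporate; CH2N2 (2.5 equiv), Et2O, 0 °C, short reaction time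
Reagents that add atoms: diazomethane, C=[N+]=[N-]
Why: Acid chloride formation followed by acylation of diazomethane (first stage of the Arndt–Eistert sequence) should give the α-diazo ketone, the second equivalent of diazomethane taking up the hydrogen chloride.

**Step 3**
Reactants: 7 ethyl 4-methylpent-3-enoate
Product: 9 triisopropyl[(5-methylhex-4-en-1-yn-1-yl)oxy]silane, via lithium ynolate 8 (not isolated)
Conditions: CH2Br2, lithium 2,2,6,6-tetramethylpiperidide, THF, −78 °C; add 7; LiN(SiMe3)2; n-BuLi, −78 °C→rt; TIPSOTf, −78 °C→0 °C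
Reagents that add atoms: dibromomethane, BrCBr; triisopropylsilyl trifluoromethanesulfonate, CC(C)[Si](OS(=O)(=O)C(F)(F)F)(C(C)C)C(C)C
Why: Kowalski ester homologation (addition of dibromomethyllithium, enolisation, bromine–lithium exchange and 1,2-shift) should give the ynolate, which the bulky silyl triflate traps on oxygen.

**Step 4**
Reactants: 6 6-(2-diazoacetyl)-3,4-dimethyl-2H-pyran-2-one; 9 triisopropyl[(5-methylhex-4-en-1-yn-1-yl)oxy]silane
Product: 13 5-hydroxy-3,4-dimethyl-6-(3-methylbut-2-en-1-yl)-7-[(triisopropylsilyl)oxy]-2H-chromen-2-one, via pyranonylketene 10 (not isolated), via cyclobutenone 11 (not isolated), via dienylketene 12 (not isolated)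
Conditions: 9 (1.5 equiv), hν (440 nm LEDs), degassed ClCH2CH2Cl, 25 °C; then 80 °C
Reagents that add atoms: none
Why: Proposed new method: visible-light Wolff rearrangement of 6 (pyranone C6 shifts to the diazo carbon, forming C8–C8a) should give ketene 10, which adds [2+2] to the siloxyalkyne to give cyclobutenone 11 (C5–C6 and C7–C8); thermal 4π ring opening to dienylketene 12, 6π-electrocyclisation onto pyranone C5 (C4a–C5) and enolisation then give phenol 13. The closest known reaction type is the Danheiser benzannulation of aryl, heteroaryl and alkenyl α-diazo ketones with siloxyalkynes; the new element is that the C5=C6 bond of a 2-pyranone acts as the vinyl partner, which should close at least as readily as a benzenoid bond because no aromatic sextet has to be broken. The benzene ring is the only ring that remains, closed by thermal disrotatory 6π-electrocyclisation of the dienylketene followed by tautomerisation, the four-membered ring being transient. No stereocentre is formed. The step needs the regiochemistry of the ketene–alkyne [2+2], secured by the polarisation of the siloxyalkyne, whose nucleophilic prenyl-bearing carbon attacks the ketene carbonyl carbon so that prenyl ends up at C6 between C5–OH and C7–OSi. Irradiation at 440 nm, where only the diazo ketone should absorb, and an excess of alkyne are chosen to spare the photolabile pyranone and coumarin chromophores and to keep the new phenol from being acylated by ketene.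

**Step 5**
Reactants: 13 5-hydroxy-3,4-dimethyl-6-(3-methylbut-2-en-1-yl)-7-[(triisopropylsilyl)oxy]-2H-chromen-2-one
Product: 14 5-methoxy-3,4-dimethyl-6-(3-methylbut-2-en-1-yl)-7-[(triisopropylsilyl)oxy]-2H-chromen-2-one
Conditions: MeI, K2CO3, acetone, 50 °C
Reagents that add atoms: iodomethane, CI
Why: Williamson etherification of the only free phenol should be clean because the C7 oxygen remains masked as its silyl ether.

**Step 6**
Reactants: 14 5-methoxy-3,4-dimethyl-6-(3-methylbut-2-en-1-yl)-7-[(triisopropylsilyl)oxy]-2H-chromen-2-one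
Product: 15 7-hydroxy-5-methoxy-3,4-dimethyl-6-(3-methylbut-2-en-1-yl)-2H-chromen-2-one
Conditions: Bu4NF, THF, 0 °C; aq. NH4Cl
Reagents that add atoms: none
Why: Fluoride-induced desilylation of an aryl silyl ether is fast at 0 °C and should leave lactone, methyl ether and prenyl group untouched.

**Step 7**
Reactants: 15 7-hydroxy-5-methoxy-3,4-dimethyl-6-(3-methylbut-2-en-1-yl)-2H-chromen-2-one
Product: 16 7-hydroxy-5-methoxy-3,4-dimethyl-6-(3-methylbut-2-en-1-yl)-2-oxo-2H-chromene-8-carbaldehyde
Conditions: MgCl2, Et3N, (CH2O)n, MeCN, 80 °C; dilute HCl work-up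
Reagents that add atoms: paraformaldehyde (as formaldehyde), C=O
Why: Magnesium-mediated ortho-formylation of phenols (Casnati–Skattebøl) delivers formaldehyde next to the magnesium phenoxide, C8 is the only free ring position, and the non-acidic conditions spare the ortho-prenyl phenol.

**Step 8**
Reactants: 16 7-hydroxy-5-methoxy-3,4-dimethyl-6-(3-methylbut-2-en-1-yl)-2-oxo-2H-chromene-8-carbaldehyde
Product: 17 7-[(tert-butyldimethylsilyl)oxy]-5-methoxy-3,4-dimethyl-6-(3-methylbut-2-en-1-yl)-2-oxo-2H-chromene-8-carbaldehyde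
Conditions: TBSOTf, 2,6-lutidine, CH2Cl2, 0 °C
Reagents that add atoms: tert-butyldimethylsilyl trifluoromethanesulfonate, CC(C)(C)[Si](C)(C)OS(=O)(=O)C(F)(F)F
Why: O-Silylation with the silyl triflate should overcome the hydrogen bond to the aldehyde and removes the acidic proton before the organochromium coupling.

**Step 9**
Reactants: 18 ethyl (3S)-3-hydroxybutanoate; 19 (2Z)-but-2-en-1-ol (3 equiv)
Product: 20 (2Z)-but-2-en-1-yl (3S)-3-hydroxybutanoate
Conditions: Ti(OEt)4 (10 mol %), toluene, 100 °C, ethanol distilled off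
Reagents that add atoms: none
Why: Titanate-catalysed transesterification is neutral, so the β-hydroxy stereocentre and the Z-alkene should be carried over unchanged.

**Step 10**
Reactants: 20 (2Z)-but-2-en-1-yl (3S)-3-hydroxybutanoate
Product: 22 (2S,3R)-2-[(1S)-1-hydroxyethyl]-3-methylpent-4-enoic acid, via dilithium dianion 21 (not isolated)
Conditions: LiN(iPr)2 (2.2 equiv), THF, −78 °C→rt, then 50 °C; aq. HCl
Reagents that add atoms: none
Why: Ester enolate Claisen rearrangement (Ireland–Claisen type) of the lithium-chelated dianion: the chelate fixes the Z(O)-enolate and, as in Fráter–Seebach alkylations, directs bond formation to the face opposite the carbinol methyl (C2 anti to the hydroxyl), while the chair transition state with the (Z)-butenyl unit sets C3 anti to C2, the future cis C5′/C6′ relationship.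

**Step 11**
Reactants: 22 (2S,3R)-2-[(1S)-1-hydroxyethyl]-3-methylpent-4-enoic acid
Product: 23 (2S,3R)-2-[(1S)-1-hydroxyethyl]-N-methoxy-N,3-dimethylpent-4-enamide
Conditions: MeNHOMe·HCl, EDC·HCl, HOBt, N-methylmorpholine, CH2Cl2, 0 °C→rt
Reagents that add atoms: N,O-dimethylhydroxylamine hydrochloride, CNOC.Cl
Why: Carbodiimide amide coupling to the Weinreb amide proceeds under near-neutral conditions that should not epimerise C2 or dehydrate the β-hydroxy acid.

**Step 12**
Reactants: 23 (2S,3R)-2-[(1S)-1-hydroxyethyl]-N-methoxy-N,3-dimethylpent-4-enamide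
Product: 24 (2S,3R)-N-methoxy-N,3-dimethyl-2-[(1S)-1-(triethylsilyloxy)ethyl]pent-4-enamide
Conditions: TESCl, imidazole, DMF, 0 °C→rt
Reagents that add atoms: chlorotriethylsilane, CC[Si](Cl)(CC)CC
Why: Silylation of the secondary alcohol blocks retro-aldol and elimination pathways in the later basic and organometallic steps.

**Step 13**
Reactants: 24 (2S,3R)-N-methoxy-N,3-dimethyl-2-[(1S)-1-(triethylsilyloxy)ethyl]pent-4-enamide
Product: 25 (5S,6R)-6-methyl-5-[(1S)-1-(triethylsilyloxy)ethyl]octa-1,7-dien-4-one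
Conditions: allylMgBr, THF, −78 °C→0 °C; cold aq. NH4Cl
Reagents that add atoms: allylmagnesium bromide, C=CC[Mg]Br
Why: Weinreb ketone synthesis stops at the ketone through the stable magnesium chelate, and the cold, buffered quench should prevent conjugation of the β,γ-alkene and epimerisation at C5.

**Step 14**
Reactants: 25 (5S,6R)-6-methyl-5-[(1S)-1-(triethylsilyloxy)ethyl]octa-1,7-dien-4-one
Product: 27 (2S,3R)-3-methyl-2-[(1S)-1-(triethylsilyloxy)ethyl]cyclohexan-1-one, via cyclohexenone 26 (not isolated)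
Conditions: second-generation Grubbs catalyst (3 mol %), CH2Cl2, 40 °C; solvent exchange; H2 (1 atm), Pd/C, EtOAc, rt
Reagents that add atoms: none
Why: Ring-closing metathesis of the two terminal alkenes closes the six-membered ring and neutral hydrogenation saturates it, so both ring stereocentres (cis) arrive unchanged from 25.

**Step 15**
Reactants: 27 (2S,3R)-3-methyl-2-[(1S)-1-(triethylsilyloxy)ethyl]cyclohexan-1-one
Product: 29 (5R,6S)-5-methyl-6-[(1S)-1-(triethylsilyloxy)ethyl]cyclohex-1-en-1-yl trifluoromethanesulfonate, via lithium enolate 28 (not isolated)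
Conditions: LiN(iPr)2, THF, −78 °C; Comins' reagent, −78 °C
Reagents that add atoms: N-(5-chloropyridin-2-yl)bis(trifluoromethanesulfonimide), Clc1ccc(N(S(=O)(=O)C(F)(F)F)S(=O)(=O)C(F)(F)F)nc1
Why: Kinetic enolisation removes a proton from the unhindered CH2 and not from the crowded tertiary α-carbon, and O-triflation at −78 °C fixes this enolate, so the epimerisable centre next to the carbonyl is never deprotonated.

**Step 16**
Reactants: 17 7-[(tert-butyldimethylsilyl)oxy]-5-methoxy-3,4-dimethyl-6-(3-methylbut-2-en-1-yl)-2-oxo-2H-chromene-8-carbaldehyde; 29 (5R,6S)-5-methyl-6-[(1S)-1-(triethylsilyloxy)ethyl]cyclohex-1-en-1-yl trifluoromethanesulfonate (1.5 equiv)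
Product: 30 7-[(tert-butyldimethylsilyl)oxy]-8-{hydroxy[(5R,6R)-5-methyl-6-[(1S)-1-(triethylsilyloxy)ethyl]cyclohex-1-en-1-yl]methyl}-5-methoxy-3,4-dimethyl-6-(3-methylbut-2-en-1-yl)-2H-chromen-2-one (both carbinol epimers)
Conditions: CrCl2 (6 equiv), NiCl2 (2 mol %), degassed DMF, rt
Reagents that add atoms: none
Why: Nozaki–Hiyama–Kishi coupling generates an alkenylchromium species from the enol triflate under nickel catalysis that adds to aldehydes only, tolerating lactone, silyl ethers and the prenyl alkene; the new carbinol centre is uncontrolled and is removed in the next step.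

**Step 17**
Reactants: 30 the allylic alcohol from step 16
Product: 31 7-[(tert-butyldimethylsilyl)oxy]-5-methoxy-3,4-dimethyl-6-(3-methylbut-2-en-1-yl)-8-{[(5R,6R)-5-methyl-6-[(1S)-1-(triethylsilyloxy)ethyl]cyclohex-1-en-1-yl]carbonyl}-2H-chromen-2-one
Conditions: Dess–Martin periodinane, NaHCO3, CH2Cl2, 0 °C→rt
Reagents that add atoms: none
Why: Dess–Martin oxidation of the benzylic and allylic alcohol should give the aryl enone under buffered, non-epimerising conditions and converge both carbinol epimers.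

**Step 18**
Reactants: 31 the bis-silyl ether from step 17
Product: 32 7-hydroxy-8-{[(5R,6R)-6-[(1S)-1-hydroxyethyl]-5-methylcyclohex-1-en-1-yl]carbonyl}-5-methoxy-3,4-dimethyl-6-(3-methylbut-2-en-1-yl)-2H-chromen-2-one (target)
Conditions: Bu4NF, AcOH (1:1), THF, 0 °C→rt
Reagents that add atoms: none
Why: Buffered fluoride desilylation cleaves the aryl and the secondary alkyl silyl ether together, the acetic acid keeping the phenol protonated so that neither oxa-Michael closure onto the enone nor acid-induced cyclisation of the prenyl group should intervene.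

**Compound list**
1 | diethyl oxalate | CCOC(=O)C(=O)OCC | starting material
2 | ethyl 2,3-dimethylbut-2-enoate | CCOC(=O)C(C)=C(C)C | starting material
3 | potassium enolate of diethyl 4,5-dimethyl-2-oxohex-4-enedioate (alkene geometry not fixed) | CCOC(=O)C([O-])=CC(C)=C(C)C(=O)OCC.[K+] | intermediate
4 | 3,4-dimethyl-2-oxo-2H-pyran-6-carboxylic acid | Cc1c(C)cc(C(=O)O)oc1=O | intermediate
5 | 3,4-dimethyl-2-oxo-2H-pyran-6-carbonyl chloride | Cc1c(C)cc(C(=O)Cl)oc1=O | intermediate
6 | 6-(2-diazoacetyl)-3,4-dimethyl-2H-pyran-2-one | Cc1c(C)cc(C(=O)C=[N+]=[N-])oc1=O | intermediate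
7 | ethyl 4-methylpent-3-enoate | CCOC(=O)CC=C(C)C | starting material
8 | lithium 5-methylhex-4-en-1-yn-1-olate | CC(C)=CCC#C[O-].[Li+] | intermediate
9 | triisopropyl[(5-methylhex-4-en-1-yn-1-yl)oxy]silane | CC(C)=CCC#CO[Si](C(C)C)(C(C)C)C(C)C | intermediate
10 | 3,4-dimethyl-6-(2-oxoethenyl)-2H-pyran-2-one (pyranonylketene) | Cc1c(C)cc(C=C=O)oc1=O | intermediate
11 | 4-(3,4-dimethyl-2-oxo-2H-pyran-6-yl)-2-(3-methylbut-2-en-1-yl)-3-[(triisopropylsilyl)oxy]cyclobut-2-en-1-one (racemic) | Cc1c(C)cc(C2C(=O)C(CC=C(C)C)=C2O[Si](C(C)C)(C(C)C)C(C)C)oc1=O | intermediate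
12 | (3E)-4-(3,4-dimethyl-2-oxo-2H-pyran-6-yl)-2-(3-methylbut-2-en-1-yl)-3-[(triisopropylsilyl)oxy]buta-1,3-dien-1-one (ketene carbon cis to the pyranone) | Cc1c(C)cc(/C=C(O[Si](C(C)C)(C(C)C)C(C)C)\C(CC=C(C)C)=C=O)oc1=O | intermediate
13 | 5-hydroxy-3,4-dimethyl-6-(3-methylbut-2-en-1-yl)-7-[(triisopropylsilyl)oxy]-2H-chromen-2-one | Cc1c(C)c2c(O)c(CC=C(C)C)c(O[Si](C(C)C)(C(C)C)C(C)C)cc2oc1=O | intermediate
14 | 5-methoxy-3,4-dimethyl-6-(3-methylbut-2-en-1-yl)-7-[(triisopropylsilyl)oxy]-2H-chromen-2-one | COc1c(CC=C(C)C)c(O[Si](C(C)C)(C(C)C)C(C)C)cc2oc(=O)c(C)c(C)c12 | intermediate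
15 | 7-hydroxy-5-methoxy-3,4-dimethyl-6-(3-methylbut-2-en-1-yl)-2H-chromen-2-one | COc1c(CC=C(C)C)c(O)cc2oc(=O)c(C)c(C)c12 | intermediate
16 | 7-hydroxy-5-methoxy-3,4-dimethyl-6-(3-methylbut-2-en-1-yl)-2-oxo-2H-chromene-8-carbaldehyde | COc1c(CC=C(C)C)c(O)c(C=O)c2oc(=O)c(C)c(C)c12 | intermediate
17 | 7-[(tert-butyldimethylsilyl)oxy]-5-methoxy-3,4-dimethyl-6-(3-methylbut-2-en-1-yl)-2-oxo-2H-chromene-8-carbaldehyde | COc1c(CC=C(C)C)c(O[Si](C)(C)C(C)(C)C)c(C=O)c2oc(=O)c(C)c(C)c12 | intermediate
18 | ethyl (3S)-3-hydroxybutanoate | CCOC(=O)C[C@H](C)O | starting material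
19 | (2Z)-but-2-en-1-ol | C/C=C\CO | starting material
20 | (2Z)-but-2-en-1-yl (3S)-3-hydroxybutanoate | C/C=C\COC(=O)C[C@H](C)O | intermediate
21 | dilithium salt of the Z(O)-enolate alkoxide of 20 | C/C=C\CO/C([O-])=C/[C@H](C)[O-].[Li+].[Li+] | intermediate
22 | (2S,3R)-2-[(1S)-1-hydroxyethyl]-3-methylpent-4-enoic acid | C=C[C@@H](C)[C@H](C(=O)O)[C@H](C)O | intermediate
23 | (2S,3R)-2-[(1S)-1-hydroxyethyl]-N-methoxy-N,3-dimethylpent-4-enamide | C=C[C@@H](C)[C@H](C(=O)N(C)OC)[C@H](C)O | intermediate
24 | (2S,3R)-N-methoxy-N,3-dimethyl-2-[(1S)-1-(triethylsilyloxy)ethyl]pent-4-enamide | C=C[C@@H](C)[C@H](C(=O)N(C)OC)[C@H](C)O[Si](CC)(CC)CC | intermediate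
25 | (5S,6R)-6-methyl-5-[(1S)-1-(triethylsilyloxy)ethyl]octa-1,7-dien-4-one | C=C[C@@H](C)[C@H](C(=O)CC=C)[C@H](C)O[Si](CC)(CC)CC | intermediate
26 | (5R,6S)-5-methyl-6-[(1S)-1-(triethylsilyloxy)ethyl]cyclohex-3-en-1-one | O=C1CC=C[C@@H](C)[C@H]1[C@H](C)O[Si](CC)(CC)CC | intermediate
27 | (2S,3R)-3-methyl-2-[(1S)-1-(triethylsilyloxy)ethyl]cyclohexan-1-one (2,3-cis) | O=C1CCC[C@@H](C)[C@H]1[C@H](C)O[Si](CC)(CC)CC | intermediate
28 | lithium (5R,6S)-5-methyl-6-[(1S)-1-(triethylsilyloxy)ethyl]cyclohex-1-en-1-olate | [Li+].[O-]C1=CCC[C@@H](C)[C@H]1[C@H](C)O[Si](CC)(CC)CC | intermediate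
29 | (5R,6S)-5-methyl-6-[(1S)-1-(triethylsilyloxy)ethyl]cyclohex-1-en-1-yl trifluoromethanesulfonate | FC(F)(F)S(=O)(=O)OC1=CCC[C@@H](C)[C@H]1[C@H](C)O[Si](CC)(CC)CC | intermediate
30 | 7-[(tert-butyldimethylsilyl)oxy]-8-{hydroxy[(5R,6R)-5-methyl-6-[(1S)-1-(triethylsilyloxy)ethyl]cyclohex-1-en-1-yl]methyl}-5-methoxy-3,4-dimethyl-6-(3-methylbut-2-en-1-yl)-2H-chromen-2-one (carbinol epimers) | COc1c(CC=C(C)C)c(O[Si](C)(C)C(C)(C)C)c(C(O)C3=CCC[C@@H](C)[C@H]3[C@H](C)O[Si](CC)(CC)CC)c2oc(=O)c(C)c(C)c12 | intermediate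
31 | 7-[(tert-butyldimethylsilyl)oxy]-5-methoxy-3,4-dimethyl-6-(3-methylbut-2-en-1-yl)-8-{[(5R,6R)-5-methyl-6-[(1S)-1-(triethylsilyloxy)ethyl]cyclohex-1-en-1-yl]carbonyl}-2H-chromen-2-one | COc1c(CC=C(C)C)c(O[Si](C)(C)C(C)(C)C)c(C(=O)C3=CCC[C@@H](C)[C@H]3[C@H](C)O[Si](CC)(CC)CC)c2oc(=O)c(C)c(C)c12 | intermediate
32 | 7-hydroxy-8-{[(5R,6R)-6-[(1S)-1-hydroxyethyl]-5-methylcyclohex-1-en-1-yl]carbonyl}-5-methoxy-3,4-dimethyl-6-(3-methylbut-2-en-1-yl)-2H-chromen-2-one | COc1c(CC=C(C)C)c(O)c(C(=O)C2=CCC[C@@H](C)[C@H]2[C@H](C)O)c2oc(=O)c(C)c(C)c12 | target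

**Totals**
Total step count: 18.
Longest linear sequence: 10 steps (steps 9–15 and 16–18 from ethyl (3S)-3-hydroxybutanoate; the coumarin branch, steps 1, 2, 4–8 and 16–18, is equally long).

**Steps most likely to fail**

Step 4 (key step, proposed new method). Two processes could defeat it. The 2-pyranone could undergo photochemical ring opening or valence isomerisation in competition with the Wolff rearrangement. The dienylketene could also be diverted (acylation of the product phenol, cycloaddition of the pyranone diene with the electron-rich alkyne) before it closes onto C5. The fallback uses known chemistry and does not set out from a numbered compound: it replaces 6 and 9 by commercial phloroglucinol and ethyl 2-methylacetoacetate and comes back to the route at 13. Pechmann condensation (H2SO4, 0 °C→rt) should give 5,7-dihydroxy-3,4-dimethyl-2H-chromen-2-one F1. Silylation of the more acidic, unhindered C7 hydroxyl (TIPSCl, imidazole, DMF, 0 °C) should give 5-hydroxy-3,4-dimethyl-7-[(triisopropylsilyl)oxy]-2H-chromen-2-one F2. Copper-catalysed O-alkylation with 3-chloro-3-methylbut-1-yne (CuCl2, DBU, MeCN, 0 °C) should give 3,4-dimethyl-5-[(2-methylbut-3-yn-2-yl)oxy]-7-[(triisopropylsilyl)oxy]-2H-chromen-2-one F3. Semihydrogenation (H2, Pd/CaCO3 poisoned with Pb(OAc)2, quinoline) should give 3,4-dimethyl-5-[(2-methylbut-3-en-2-yl)oxy]-7-[(triisopropylsilyl)oxy]-2H-chromen-2-one F4. Aromatic Claisen rearrangement (N,N-diethylaniline, 150 °C) can reach only C6, the single free ortho position of O5, and should deliver the prenyl group there to give 13.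

Step 16. Formation of the alkenylchromium species from the hindered enol triflate may be slow, so that reduction of the triflate or loss of the aryl silyl ether outruns addition to the doubly ortho-substituted aldehyde. The fallback sets out from 29 (with 17) and comes back at 30. Miyaura borylation of 29 (bis(pinacolato)diboron, PdCl2(PPh3)2, PPh3, KOPh, toluene, 50 °C) should give 2-{(5R,6R)-5-methyl-6-[(1S)-1-(triethylsilyloxy)ethyl]cyclohex-1-en-1-yl}-4,4,5,5-tetramethyl-1,3,2-dioxaborolane F5. Rhodium-catalysed 1,2-addition of this alkenylboronate to aldehyde 17 ([Rh(OH)(cod)]2, dioxane/H2O, 60 °C) should then give allylic alcohol 30.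

Step 3. Deprotonation at the doubly activated α-CH2 of the β,γ-unsaturated ester may compete with addition of dibromomethyllithium, giving a dienolate and alkene migration instead of the ynolate. The fallback sets out from 7 and comes back at 8 (and so 9). Reduction (iBu2AlH, CH2Cl2, −78 °C) should give 4-methylpent-3-enal F6. Corey–Fuchs olefination (CBr4, PPh3, CH2Cl2, 0 °C) should give 1,1-dibromo-5-methylhexa-1,4-diene F7. n-BuLi (2.1 equiv, THF, −78 °C) should give (5-methylhex-4-en-1-yn-1-yl)lithium F8. Oxidation of this acetylide with lithium tert-butyl peroxide (from t-BuOOH and LiN(SiMe3)2, −78 °C→0 °C) should give ynolate 8, which is silylated with TIPSOTf as in step 3.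

**Further compounds**
F1 | step 4 | 5,7-dihydroxy-3,4-dimethyl-2H-chromen-2-one | Cc1c(C)c2c(O)cc(O)cc2oc1=O
F2 | step 4 | 5-hydroxy-3,4-dimethyl-7-[(triisopropylsilyl)oxy]-2H-chromen-2-one | Cc1c(C)c2c(O)cc(O[Si](C(C)C)(C(C)C)C(C)C)cc2oc1=O
F3 | step 4 | 3,4-dimethyl-5-[(2-methylbut-3-yn-2-yl)oxy]-7-[(triisopropylsilyl)oxy]-2H-chromen-2-one | Cc1c(C)c2c(OC(C)(C)C#C)cc(O[Si](C(C)C)(C(C)C)C(C)C)cc2oc1=O
F4 | step 4 | 3,4-dimethyl-5-[(2-methylbut-3-en-2-yl)oxy]-7-[(triisopropylsilyl)oxy]-2H-chromen-2-one | Cc1c(C)c2c(OC(C)(C)C=C)cc(O[Si](C(C)C)(C(C)C)C(C)C)cc2oc1=O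
F5 | step 16 | 2-{(5R,6R)-5-methyl-6-[(1S)-1-(triethylsilyloxy)ethyl]cyclohex-1-en-1-yl}-4,4,5,5-tetramethyl-1,3,2-dioxaborolane | CC1(C)OB(OC1(C)C)C2=CCC[C@@H](C)[C@H]2[C@H](C)O[Si](CC)(CC)CC
F6 | step 3 | 4-methylpent-3-enal | CC(C)=CCC=O
F7 | step 3 | 1,1-dibromo-5-methylhexa-1,4-diene | CC(C)=CCC=C(Br)Br
F8 | step 3 | (5-methylhex-4-en-1-yn-1-yl)lithium | CC(C)=CCC#C[Li]
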